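**Strategy.** The route rests on disconnecting the lactone (oxolane) ring across its C2–C3 bond, which joins the O1-bearing carbinol carbon C2 to the carboxyl-bearing C3. The ring is read as an aldehyde C=O (O1, C2 and the chain) annulated onto the three-carbon C3–C4(=CH2)–C5(=O) unit of an itaconate. In one operation a chiral chromium catalyst adds di-tert-butyl 2-(bromomethyl)fumarate through its ester-bearing γ-carbon to (S)-15-hydroxyhexadecanal, creating C2–C3, both ring stereocentres and the exo-methylene. Acid in the same operation then closes the γ-lactone and frees the acid. The precursors are a linear hydroxy aldehyde and an achiral allylic bromide.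

Key step: step 5

Assumption: 12-bromododec-1-ene, (S)-propylene oxide and itaconic acid are taken as commercial.
Assumption (chemistry): L* is (R,R)-1,8-bis(4-isopropyl-4,5-dihydro-1,3-oxazol-2-yl)-3,6-diphenyl-9H-carbazole. It is assumed to direct the allylchromium reagent to the Re face of the aldehyde. If a model aldehyde shows the opposite sense, the (S,S)-antipode is used and nothing else changes.

Step 1
Reactants: 1 12-bromododec-1-ene; 2 (2S)-2-methyloxirane
Product: 4 (2S)-pentadec-14-en-2-ol, via dodec-11-enylmagnesium bromide 3 (not isolated)
Conditions: Mg turnings, THF, 40 °C; then CuI (10 mol %), 2, −30 °C to 0 °C; aq. HCl (1 M)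
Reagents that add atoms: none
Why: Grignard formation followed by copper-catalysed SN2 ring opening of the epoxide at its unsubstituted CH2 carbon should give the secondary alcohol, and since the stereocentre of 2 is not attacked its (S) configuration is carried unchanged into 4.

Step 2
Reactants: 4 (2S)-pentadec-14-en-2-ol
Product: 5 (15S)-15-hydroxyhexadecanal
Conditions: Rh(acac)(CO)2 (0.5 mol %), Xantphos (2 mol %), CO/H2 (1:1, 10 bar), toluene, 80 °C
Reagents that add atoms: carbon monoxide, [C-]#[O+]
Why: Rhodium-catalysed hydroformylation with the wide-bite-angle diphosphine should place the formyl group on the terminal carbon (linear selectivity), adding the one carbon that completes the C16 chain while the free secondary alcohol and its stereocentre stay untouched.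

Step 3
Reactants: 6 itaconic acid
Product: 7 di-tert-butyl 2-methylidenebutanedioate
Conditions: isobutylene (excess), H2SO4 (cat.), CH2Cl2, sealed vessel, rt
Reagents that add atoms: 2-methylpropene, CC(C)=C
Why: Acid-catalysed addition of both carboxylic acids to isobutylene (tert-butyl ester formation through the tert-butyl cation) should give the diester, whose ester groups later fall off under acid alone.

Step 4
Reactants: 7 di-tert-butyl 2-methylidenebutanedioate
Product: 9 di-tert-butyl (2Z)-2-(bromomethyl)but-2-enedioate, via dibromide 8 (not isolated)
Conditions: Br2, CH2Cl2, 0 °C to rt, dark; then Et3N (1.05 equiv), 0 °C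
Reagents that add atoms: bromine, BrBr
Why: Electrophilic addition of bromine to the 1,1-disubstituted alkene gives dibromide 8, from which triethylamine removes HBr (E2 elimination of the tertiary bromide with the acidic C3–H) to leave the allylic bromide with the two esters trans, the more stable fumarate geometry.

Step 5
Reactants: 5 (15S)-15-hydroxyhexadecanal; 9 di-tert-butyl (2Z)-2-(bromomethyl)but-2-enedioate
Product: 13 (2S,3S)-2-[(14S)-14-hydroxypentadecyl]-4-methylidene-5-oxooxolane-3-carboxylic acid, via silylated aldehyde 10 (not isolated), via bis-silyl syn adduct 11 (not isolated), via seco hydroxy diacid 12 (not isolated)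
Conditions: TMSCl (3 equiv), iPr2NEt (1.2 equiv), THF, 0 °C; then 9, CrCl2 (10 mol %), L* (12 mol %), Mn powder, THF, 0 °C to rt; filter (Celite), concentrate; then TFA/CH2Cl2/H2O (30:65:5), 0 °C to rt; aqueous work-up
Reagents that add atoms: none
Why: Divalent chromium bound to L* reduces allylic bromide 9 in two one-electron steps to an allylchromium species of trivalent chromium, which adds to the aldehyde of 10 through a six-membered chair transition state with allylic transposition (SE2'), so that the ester-bearing γ-carbon becomes C3, the aldehyde carbon becomes C2 and the former CH2Br carbon becomes the exo-methylene, while TMSCl releases the adduct from chromium as silyl ether 11 and Mn returns chromium to the divalent state. The closest known reaction type is the catalytic enantioselective Nozaki–Hiyama–Kishi 2-(alkoxycarbonyl)allylation of aliphatic aldehydes followed by lactonization, here run with a 2-(bromomethyl)acrylate that carries an ester on its γ-carbon. The oxolane ring closes as a formal [3+2] annulation: once C2–C3 is made, TFA removes the silyl and tert-butyl groups and the C2 hydroxyl of 12 acylates the acrylic carboxyl (5-exo-trig lactonization, γ-lactone preferred over β-lactone) with retention at C2. C2 (S) is set by the chiral ligand on chromium, which directs attack to the Re face of the aldehyde, and C3 (S) follows from the chair transition state, in which the fumarate geometry (γ-ester cis to the chromium-bearing CH2) leads to the syn adduct and hence the 2,3-cis lactone. The step needs catalyst control over a ligand-free Mn-mediated background allylation and retention of the fumarate geometry in the allylchromium species, and the thermodynamic preference for the trans diester secures the latter. The second stage uses acid only, so neither epimerization at C3 nor migration of the exo-methylene into the ring is expected.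

**Compound list**

1 | 12-bromododec-1-ene | C=CCCCCCCCCCCBr | starting material
2 | (2S)-2-methyloxirane ((S)-propylene oxide) | C[C@H]1CO1 | starting material
3 | dodec-11-en-1-ylmagnesium bromide | C=CCCCCCCCCCC[Mg]Br | intermediate
4 | (2S)-pentadec-14-en-2-ol | C[C@H](O)CCCCCCCCCCCC=C | intermediate
5 | (15S)-15-hydroxyhexadecanal | C[C@H](O)CCCCCCCCCCCCCC=O | intermediate
6 | itaconic acid (2-methylidenebutanedioic acid) | C=C(CC(=O)O)C(=O)O | starting material
7 | di-tert-butyl 2-methylidenebutanedioate | C=C(CC(=O)OC(C)(C)C)C(=O)OC(C)(C)C | intermediate
8 | di-tert-butyl 2-bromo-2-(bromomethyl)butanedioate (racemic) | CC(C)(C)OC(=O)CC(Br)(CBr)C(=O)OC(C)(C)C | intermediate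
9 | di-tert-butyl (2Z)-2-(bromomethyl)but-2-enedioate | CC(C)(C)OC(=O)/C=C(\CBr)C(=O)OC(C)(C)C | intermediate
10 | (15S)-15-[(trimethylsilyl)oxy]hexadecanal | C[C@H](O[Si](C)(C)C)CCCCCCCCCCCCCC=O | intermediate
11 | di-tert-butyl (2S)-2-[(1S,15S)-1,15-bis(trimethylsilyloxy)hexadecyl]-3-methylidenebutanedioate | C[Si](C)(C)O[C@@H](CCCCCCCCCCCCC[C@H](C)O[Si](C)(C)C)[C@H](C(=C)C(=O)OC(C)(C)C)C(=O)OC(C)(C)C | intermediate
12 | (2S)-2-[(1S,15S)-1,15-dihydroxyhexadecyl]-3-methylidenebutanedioic acid | O[C@@H](CCCCCCCCCCCCC[C@H](C)O)[C@H](C(=C)C(=O)O)C(=O)O | intermediate
13 | (2S,3S)-2-[(14S)-14-hydroxypentadecyl]-4-methylidene-5-oxooxolane-3-carboxylic acid | C=C1C(=O)O[C@@H](CCCCCCCCCCCCC[C@H](C)O)[C@H]1C(=O)O | target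

**Total step count:** 5
**Longest linear sequence:** 3 steps (steps 1, 2 and 5; the branch through steps 3, 4 and 5 is equally long)

**Steps most likely to fail**

1. Step 5 (key step). The risks are poor facial selectivity at the aldehyde through the ligand-free Mn-mediated background allylation, and erosion of syn selectivity through geometric equilibration of the allylchromium species. Either would give ring stereoisomers that the remote stereocentre does not help to separate. The fallback gives up catalyst control and separates afterwards. It sets out from 5 and 9: an indium-mediated Barbier allylation (In powder, THF/H2O, rt), which proceeds through a closed transition state, should give the syn adduct di-tert-butyl 2-[(15S)-1,15-dihydroxyhexadecyl]-3-methylidenebutanedioate F1 as both configurations of the new stereocentre pair in comparable amounts. TFA/CH2Cl2 then cleaves the esters and lactonizes to a mixture of 13 and its ring-antipodal diastereomer (2R,3R)-2-[(14S)-14-hydroxypentadecyl]-4-methylidene-5-oxooxolane-3-carboxylic acid F2. Preparative HPLC on a chiral stationary phase (cellulose tris(3,5-dimethylphenylcarbamate)) should remove F2, and the fallback comes back to the route at 13.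

2. Step 4. The risks are loss of tert-butyl groups through adventitious HBr during bromination, formation of the maleate-type geometric isomer, and quaternization of the allylic bromide by triethylamine. The fallback replaces ionic addition–elimination by radical allylic bromination. It sets out from 7: DBU (cat.) in toluene at 60 °C should isomerize the alkene into conjugation to give di-tert-butyl (2E)-2-methylbut-2-enedioate F3. Wohl–Ziegler bromination (NBS, AIBN cat., solid NaHCO3, PhCF3, 80 °C) should then brominate the allylic methyl group with equilibration to the fumarate geometry, and the fallback comes back at 9.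

3. Step 2. The risks are formation of the branched aldehyde, migration of the double bond before carbonylation, and self-condensation of the hydroxy aldehyde on standing. The fallback builds the extra carbon by olefination instead of carbonylation. It sets out from 4:
   - Hydroboration–oxidation (9-BBN, THF; then NaOH/H2O2) should give (14S)-pentadecane-1,14-diol F4.
   - Oxidation selective for the primary alcohol (TEMPO cat., PhI(OAc)2, CH2Cl2) should give (14S)-14-hydroxypentadecanal F5.
   - Wittig methoxymethylenation (Ph3P=CHOMe from the phosphonium chloride and KOtBu, THF, 0 °C) should give (2S)-16-methoxyhexadec-15-en-2-ol F6 as an E/Z mixture.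
   - Hydrolysis of the enol ether (aq. HCl, THF, rt) comes back to the route at 5.

Further compounds
F1 | step 5 | di-tert-butyl 2-[(15S)-1,15-dihydroxyhexadecyl]-3-methylidenebutanedioate (syn adduct, both configurations of the new stereocentre pair) | C=C(C(=O)OC(C)(C)C)C(C(O)CCCCCCCCCCCCC[C@H](C)O)C(=O)OC(C)(C)C
F2 | step 5 | (2R,3R)-2-[(14S)-14-hydroxypentadecyl]-4-methylidene-5-oxooxolane-3-carboxylic acid | C=C1C(=O)O[C@H](CCCCCCCCCCCCC[C@H](C)O)[C@@H]1C(=O)O
F3 | step 4 | di-tert-butyl (2E)-2-methylbut-2-enedioate | C/C(=C\C(=O)OC(C)(C)C)C(=O)OC(C)(C)C
F4 | step 2 | (14S)-pentadecane-1,14-diol | C[C@H](O)CCCCCCCCCCCCCO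
F5 | step 2 | (14S)-14-hydroxypentadecanal | C[C@H](O)CCCCCCCCCCCCC=O
F6 | step 2 | (2S)-16-methoxyhexadec-15-en-2-ol (E/Z mixture) | C[C@H](O)CCCCCCCCCCCCC=COC
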